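The target is the monoacetate of a C2-symmetric anti-1,3-diol. An axis through C4 exchanges C3 with C5, C1 with C7, and catechol ring A (on C1) with ring B (on C7); only the acetyl on O3 breaks it. The route therefore rests on cutting both aryl–CH2 bonds, C1–ring A and C7–ring B. In one flask, unprotected (3S,5S)-hepta-1,6-diene-3,5-diol, which already holds both stereocentres, is hydroborated at both vinyl groups and coupled twice with 4-bromo-1,2-bis(benzyloxy)benzene (two-directional B-alkyl Suzuki–Miyaura coupling). This gives the whole diarylheptanoid skeleton. The homotopic hydroxyls then allow an unambiguous orthoester monoacetylation, and hydrogenolysis frees the catechols.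

Key step: step 4

Assumption: 1,5-dichloropentane-2,4-dione 3 is taken as a catalogue building block; the chain is numbered from C1 (next to ring A) through C3 (acetate) and C5 (hydroxyl) to C7 (next to ring B), and the target SMILES reads as (3R,5R), the anti series.

Step 1
Reactants: 1 4-bromocatechol (4-bromobenzene-1,2-diol)
Product: 2 4-bromo-1,2-bis(benzyloxy)benzene
Conditions: BnBr (2.3 equiv), K2CO3 (3 equiv), DMF, rt to 60 °C
Reagents that add atoms: benzyl bromide, BrCc1ccccc1
Why: Williamson ether synthesis, in which both phenoxides displace bromide from the benzylic halide while the aryl bromide stays inert; benzyl ethers are chosen because they tolerate borane, hydroxide and mild acid and are removed at the end by neutral hydrogenolysis that spares the acetate.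

Step 2
Reactants: 3 1,5-dichloropentane-2,4-dione
Product: 4 (2S,4S)-1,5-dichloropentane-2,4-diol
Conditions: H2 (80 bar), RuCl2[(R)-BINAP] (0.2 mol %), MeOH, 80 °C; recrystallisation
Reagents that add atoms: none
Why: Noyori asymmetric hydrogenation of a 1,3-diketone, in which the (R)-BINAP complex of divalent ruthenium reduces the chelated ketone from the face that turns pentane-2,4-dione into its (R,R)-diol and then reduces the hydroxy ketone under matched catalyst control to the anti diol, which is (2S,4S) here only because CH2Cl outranks the central CH2, while a wrong-face event ends in the meso diol that recrystallisation should remove.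

Step 3
Reactants: 4 (2S,4S)-1,5-dichloropentane-2,4-diol
Product: 6 (3S,5S)-hepta-1,6-diene-3,5-diol, via bis-epoxide 5 (not isolated)
Conditions: Me3SI (10 equiv), n-BuLi (9.5 equiv), THF, −15 °C; then 4, −15 °C to rt
Reagents that add atoms: trimethylsulfonium iodide, C[S+](C)C.[I-]
Why: One-carbon homologation of terminal epoxides to allylic alcohols with dimethylsulfonium methylide, in which the ylide first acts as base and closes both chlorohydrins to 5, then opens each oxirane at its CH2 terminus, and further ylide triggers loss of dimethyl sulfide from the betaine; no C–O bond at a stereocentre is broken, so the configuration of 4 passes unchanged into C3 and C5 of 6.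

Step 4
Reactants: 6 (3S,5S)-hepta-1,6-diene-3,5-diol; 2 4-bromo-1,2-bis(benzyloxy)benzene (2.3 equiv)
Product: 8 (3R,5R)-1,7-bis[3,4-bis(benzyloxy)phenyl]heptane-3,5-diol, via tetraboryl adduct 7 (not isolated)
Conditions: 9-BBN (4.5 equiv), THF, 0 to 40 °C until H2 evolution ends; then 2, PdCl2(dppf) (5 mol %), 3 M aq NaOH, THF, 65 °C
Reagents that add atoms: none
Why: 9-BBN first converts both hydroxyls into B-alkoxy-9-BBN groups with loss of H2 and then adds anti-Markovnikov to both vinyl groups, so that boron sits on C1 and C7 in 7; hydroxide turns each trialkylborane into its borate, zerovalent palladium inserts into the C–Br bond of 2, the primary alkyl group is transferred to divalent palladium and reductive elimination forms the C(sp3)–C(sp2) bond, after which the same cycle runs at the other terminus. The closest known reaction type is the hydroboration/B-alkyl Suzuki–Miyaura coupling of terminal alkenes that carry an allylic oxygen substituent, used here in two-directional form. No ring is closed and no stereocentre is made, because C3 and C5 come from 6, lie two bonds away from the reacting carbons and have no pathway for epimerisation under borane or aqueous hydroxide. The step needs terminal regioselectivity in the hydroboration, which the bulk of 9-BBN and the inductive effect of the allylic oxygen secure, and transfer of the primary alkyl group rather than a bridgehead B–C bond, which is inherent to B-alkyl-9-BBN reagents. β-Hydride elimination from the alkylpalladium intermediate is held back by the wide bite angle of dppf, and the only base-sensitive function of the target, the acetate, is not yet present. Because the C2 axis makes the two termini homotopic, the mono-coupled stage is a single species and no end differentiation is needed, so whichever hydroxyl is acetylated later, the aryl–CH2 bond on its side stems from this step.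

Step 5
Reactants: 8 (3R,5R)-1,7-bis[3,4-bis(benzyloxy)phenyl]heptane-3,5-diol
Product: 10 (3R,5R)-1,7-bis[3,4-bis(benzyloxy)phenyl]-5-hydroxyheptan-3-yl acetate, via cyclic orthoacetate 9 (not isolated)
Conditions: MeC(OMe)3 (3 equiv), CSA (5 mol %), CH2Cl2, rt; then 80% aq AcOH, 0 °C to rt
Reagents that add atoms: trimethyl orthoacetate, CC(OC)(OC)OC; water, O
Why: Orthoester method of diol monoacylation, in which acid-catalysed exchange gives the six-membered orthoacetate 9 and its hydrolysis through the 1,3-dioxan-2-ylium ion can release only one acetate and one free hydroxyl; both C–O bonds at the stereocentres stay intact, and since O3 and O5 are homotopic, either mode of opening (and any later 1,3-acyl shift) gives the same compound.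

Step 6
Reactants: 10 (3R,5R)-1,7-bis[3,4-bis(benzyloxy)phenyl]-5-hydroxyheptan-3-yl acetate
Product: 11 (3R,5R)-1,7-bis(3,4-dihydroxyphenyl)-5-hydroxyheptan-3-yl acetate (target)
Conditions: H2 (1 atm), 10% Pd/C, degassed EtOAc/EtOH, rt; filtration and concentration under argon
Reagents that add atoms: none
Why: Catalytic hydrogenolysis cleaves the four benzyl aryl ethers under neutral conditions, while the secondary acetate and alcohol are not benzylic and are untouched, so both stereocentres and the ester should survive; exclusion of air protects the free catechols.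

Compound list
1 | 4-bromocatechol (4-bromobenzene-1,2-diol) | Oc1ccc(Br)cc1O | starting material
2 | 4-bromo-1,2-bis(benzyloxy)benzene | Brc1ccc(OCc2ccccc2)c(OCc2ccccc2)c1 | intermediate
3 | 1,5-dichloropentane-2,4-dione | ClCC(=O)CC(=O)CCl | starting material
4 | (2S,4S)-1,5-dichloropentane-2,4-diol | O[C@H](CCl)C[C@H](O)CCl | intermediate
5 | (2S,4S)-1,2:4,5-diepoxypentane (bis-epoxide) | C1O[C@H]1C[C@H]1CO1 | intermediate
6 | (3S,5S)-hepta-1,6-diene-3,5-diol | O[C@H](C=C)C[C@H](O)C=C | intermediate
7 | (3R,5R)-1,7-bis(9-borabicyclo[3.3.1]nonan-9-yl)-3,5-bis(9-borabicyclo[3.3.1]nonan-9-yloxy)heptane (tetraboryl adduct) | C1CCC2CCCC1B2O[C@H](CCB1C2CCCC1CCC2)C[C@H](OB1C2CCCC1CCC2)CCB1C2CCCC1CCC2 | intermediate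
8 | (3R,5R)-1,7-bis[3,4-bis(benzyloxy)phenyl]heptane-3,5-diol | O[C@H](CCc1ccc(OCc2ccccc2)c(OCc2ccccc2)c1)C[C@H](O)CCc1ccc(OCc2ccccc2)c(OCc2ccccc2)c1 | intermediate
9 | (4R,6R)-4,6-bis{2-[3,4-bis(benzyloxy)phenyl]ethyl}-2-methoxy-2-methyl-1,3-dioxane (cyclic orthoacetate; C2 is not a stereocentre) | COC1(C)O[C@H](CCc2ccc(OCc3ccccc3)c(OCc3ccccc3)c2)C[C@@H](CCc2ccc(OCc3ccccc3)c(OCc3ccccc3)c2)O1 | intermediate
10 | (3R,5R)-1,7-bis[3,4-bis(benzyloxy)phenyl]-5-hydroxyheptan-3-yl acetate | CC(=O)O[C@H](CCc1ccc(OCc2ccccc2)c(OCc2ccccc2)c1)C[C@H](O)CCc1ccc(OCc2ccccc2)c(OCc2ccccc2)c1 | intermediate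
11 | (3R,5R)-1,7-bis(3,4-dihydroxyphenyl)-5-hydroxyheptan-3-yl acetate | CC(=O)O[C@H](CCc1ccc(O)c(O)c1)C[C@H](O)CCc1ccc(O)c(O)c1 | target

Total step count: 6
Longest linear sequence: 5 steps (3 → 4 → 6 → 8 → 10 → 11)

Steps most likely to fail

Step 4 (key step). The hydroxyls may consume borane and leave vinyl groups unreacted. Oxidative addition into the electron-rich aryl bromide may be slow. Protodeboronation or β-hydride elimination may intervene before the second coupling, so that mono-arylated material accumulates. The fallback forms the same aryl–carbon bonds at the alkene oxidation level.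
- Starting from 6, the diol is tied up with 2,2-dimethoxypropane and catalytic CSA as the acetonide (4S,6S)-2,2-dimethyl-4,6-divinyl-1,3-dioxane F1.
- A double Mizoroki–Heck reaction with 2 (Pd(OAc)2, P(o-tol)3, NaOAc, DMF, 110 °C) should give (4S,6S)-4,6-bis{(E)-2-[3,4-bis(benzyloxy)phenyl]ethenyl}-2,2-dimethyl-1,3-dioxane F2.
- Diimide (TsNHNH2, NaOAc, aqueous DME, reflux) saturates both alkenes without touching the benzyl ethers or the allylic C–O bonds and gives (4R,6R)-4,6-bis{2-[3,4-bis(benzyloxy)phenyl]ethyl}-2,2-dimethyl-1,3-dioxane F3.
- 80% aqueous AcOH removes the acetonide, and the route is rejoined at 8.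

Step 3. The first-formed alkoxide may attack the remaining oxirane, the bis-epoxide may oligomerise under the strongly basic ylide conditions, and the small water-soluble diol may be lost on work-up. The fallback brings in C1 and C7 already attached to boron, so no alkene is needed.
- Starting from 4, bis-epoxide 5 is made separately with powdered KOH in Et2O and isolated by distillation.
- Compound 5 is then opened at both CH2 termini with bis[(pinacolato)boryl]methane (CuI, LiOt-Bu, THF, rt) to give (3R,5R)-1,7-bis(4,4,5,5-tetramethyl-1,3,2-dioxaborolan-2-yl)heptane-3,5-diol F4.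
- This bis(primary alkylboronate) is coupled twice with 2 (Pd(OAc)2, RuPhos, K2CO3, toluene/water, 90 °C), which bypasses 6 and 7 and rejoins the route at 8.

Step 5. Orthoester formation may be incomplete, because the 1,3-dioxane from an anti diol must carry one side chain axial, and premature hydrolysis may return the diol. The fallback over-acylates and then removes one ester.
- Starting from 8, exhaustive acetylation (Ac2O, pyridine, DMAP, CH2Cl2) gives (3R,5R)-1,7-bis[3,4-bis(benzyloxy)phenyl]heptane-3,5-diyl diacetate F5.
- One of its two homotopic esters is taken off by partial methanolysis (K2CO3, MeOH/THF, 0 °C, stopped early), with recovered diacetate and diol recycled. The route is rejoined at 10.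

Further compounds
F1 | step 4 | (4S,6S)-2,2-dimethyl-4,6-divinyl-1,3-dioxane | CC1(C)O[C@H](C=C)C[C@@H](C=C)O1
F2 | step 4 | (4S,6S)-4,6-bis{(E)-2-[3,4-bis(benzyloxy)phenyl]ethenyl}-2,2-dimethyl-1,3-dioxane | CC1(C)O[C@H](/C=C/c2ccc(OCc3ccccc3)c(OCc3ccccc3)c2)C[C@@H](/C=C/c2ccc(OCc3ccccc3)c(OCc3ccccc3)c2)O1
F3 | step 4 | (4R,6R)-4,6-bis{2-[3,4-bis(benzyloxy)phenyl]ethyl}-2,2-dimethyl-1,3-dioxane | CC1(C)O[C@H](CCc2ccc(OCc3ccccc3)c(OCc3ccccc3)c2)C[C@@H](CCc2ccc(OCc3ccccc3)c(OCc3ccccc3)c2)O1
F4 | step 3 | (3R,5R)-1,7-bis(4,4,5,5-tetramethyl-1,3,2-dioxaborolan-2-yl)heptane-3,5-diol | O[C@H](CCB1OC(C)(C)C(C)(C)O1)C[C@H](O)CCB1OC(C)(C)C(C)(C)O1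
F5 | step 5 | (3R,5R)-1,7-bis[3,4-bis(benzyloxy)phenyl]heptane-3,5-diyl diacetate | CC(=O)O[C@H](CCc1ccc(OCc2ccccc2)c(OCc2ccccc2)c1)C[C@H](OC(C)=O)CCc1ccc(OCc2ccccc2)c(OCc2ccccc2)c1
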